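The synthesis rests on cutting the C5'–C6' bond of ring B (C1' bears the CH2 bridge, C3' the methyl, C5' the butanoyl group). The oxygens at C2', C4' and C6' alternate around this ring as in a folded 3,5,7-trioxodecanoate, and that pattern is what the key step exploits. The chain is stored as a 4-hydroxy-2-pyrone; Mg(OMe)2 unmasks the triketo ester and closes ring B by Claisen condensation in one operation, giving the target directly because the chelated ring A phenol is carried free. The precursor is a 4-hydroxy-5-methyl-6-(2-oxopentyl)-2-pyrone carrying the complete ring A benzyl group at C3, made by reductive coupling of a pyrone with a ring A aldehyde.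

Key step: step 8

Remark on the chemistry: the ring A phenol is hydrogen-bonded to its ortho butanoyl group and should be inert in every step, so no protecting group is used and no deprotection follows the key step; lithium species generated before an electrophile or a quench is added are numbered as intermediates.

Step 1
Reactants: 1 3-methylpentane-2,4-dione
Product: 3 4-methyl-3,5-dioxohexanoic acid, via dilithium dienediolate 2 (not isolated)
Conditions: LiN(iPr)2 (2.2 equiv, commercial solution), THF, −78 → 0 °C; excess CO2 (dry ice/Et2O), −78 °C → rt; then aq HCl, 0 °C; used crude and cold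
Reagents that add atoms: carbon dioxide, O=C=O
Why: Carboxylation of a β-diketone 1,3-dianion takes place at the terminal, last-formed and most basic carbanion, so the CO2H should end on the former acetyl methyl group, and the only sp3 stereocentre (C4) is an enolisable position of no consequence.

Step 2
Reactants: 3 4-methyl-3,5-dioxohexanoic acid
Product: 5 4-hydroxy-5,6-dimethyl-2H-pyran-2-one, via acyl imidazolide 4 (not isolated)
Conditions: CDI (1.1 equiv), THF, rt; then aq HCl
Reagents that add atoms: none
Why: Activation of the acid as its imidazolide lets the enol oxygen of the distal acetyl group close the six-membered lactone by intramolecular O-acylation (CDI-mediated lactonisation of a 3,5-dioxo acid), and tautomerisation should give the stable 4-hydroxy-2-pyrone.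

Step 3
Reactants: 5 4-hydroxy-5,6-dimethyl-2H-pyran-2-one, 6 N-methoxy-N-methylbutanamide
Product: 9 4-hydroxy-5-methyl-6-(2-oxopentyl)-2H-pyran-2-one, via pyrone dianion 7 (not isolated), via tetrahedral Weinreb adduct 8 (not isolated)
Conditions: LiN(iPr)2 (2.2 equiv), THF, −78 → −20 °C; 6 (1.1 equiv), −78 → 0 °C; then aq HCl
Reagents that add atoms: none
Why: Double deprotonation gives the 4-olate/6-CH2 vinylogous dianion (the 5-methyl is cross-conjugated and not acidic), and its carbon terminus should be acylated by the Weinreb amide through a chelated tetrahedral adduct that lasts until the quench, so the more acidic product never consumes base (C-acylation of a 4-hydroxy-6-methyl-2-pyrone dianion).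

Step 4
Reactants: 10 2,5-dimethylresorcinol, 11 butanoyl chloride
Product: 12 1-(2,4-dihydroxy-3,6-dimethylphenyl)butan-1-one
Conditions: AlCl3 (2.5 equiv), PhNO2, 0 → 50 °C; then ice, aq HCl
Reagents that add atoms: none
Why: Friedel–Crafts acylation of a symmetric resorcinol, in which the two free positions are equivalent, each ortho to one hydroxyl and para to the other, and the first acyl group should deactivate the ring against a second acylation.

Step 5
Reactants: 12 1-(2,4-dihydroxy-3,6-dimethylphenyl)butan-1-one
Product: 13 1-(2-hydroxy-4-methoxy-3,6-dimethylphenyl)butan-1-one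
Conditions: MeI (1.1 equiv), K2CO3 (1.1 equiv), acetone, rt
Reagents that add atoms: iodomethane, CI
Why: Williamson methylation under weak base should select the free 4-OH (para to the ketone) over the 2-OH, which is held in a hydrogen bond to the ketone and flanked by two substituents.

Step 6
Reactants: 13 1-(2-hydroxy-4-methoxy-3,6-dimethylphenyl)butan-1-one
Product: 15 3-butanoyl-4-hydroxy-6-methoxy-2,5-dimethylbenzaldehyde, via α-chloro ether 14 (not isolated)
Conditions: Cl2CHOMe (1.5 equiv), TiCl4 (3 equiv), CH2Cl2, 0 °C → rt; then ice-water
Reagents that add atoms: dichloromethyl methyl ether, COC(Cl)Cl; water, O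
Why: Rieche formylation should attack the single free ring position, which is para to the phenol, ortho to the methoxy group and meta to the ketone, because the small chloro(methoxy)carbenium electrophile tolerates two flanking substituents and, unlike a Vilsmeier reagent, does not turn the ortho-hydroxy ketone into a chromone.

Step 7
Reactants: 9 4-hydroxy-5-methyl-6-(2-oxopentyl)-2H-pyran-2-one, 15 3-butanoyl-4-hydroxy-6-methoxy-2,5-dimethylbenzaldehyde
Product: 17 3-[(3-butanoyl-4-hydroxy-6-methoxy-2,5-dimethylphenyl)methyl]-4-hydroxy-5-methyl-6-(2-oxopentyl)-2H-pyran-2-one, via arylidene pyrandione 16 (not isolated)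
Conditions: L-proline (20 mol %), Hantzsch ester (diethyl 2,6-dimethyl-1,4-dihydropyridine-3,5-dicarboxylate, 1.2 equiv), CH2Cl2/EtOH, rt → 40 °C
Reagents that add atoms: none
Why: Organocatalytic reductive alkylation, in which Knoevenagel condensation at the strongly acidic C3 of the 4-hydroxypyrone gives an arylidene dione that accepts hydride from the Hantzsch ester at the benzylic carbon, while the far less acidic side-chain methylene and both ketones should stay untouched.

Step 8
Reactants: 17 3-[(3-butanoyl-4-hydroxy-6-methoxy-2,5-dimethylphenyl)methyl]-4-hydroxy-5-methyl-6-(2-oxopentyl)-2H-pyran-2-one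
Product: 19 1-[3-[(3-butanoyl-2,4,6-trihydroxy-5-methylphenyl)methyl]-6-hydroxy-4-methoxy-2,5-dimethylphenyl]butan-1-one, via triketo methyl ester 18 (not isolated)
Conditions: Mg(OMe)2 (8 equiv, commercial solution in MeOH), MeOH, reflux, Ar; then cold 1 M aq HCl
Reagents that add atoms: none
Why: Methoxide adds to the lactone carbonyl of 17 and the ring opens to the triketo methyl ester 18, which magnesium holds as a chelated polyenolate. The methylene carbanion C5', flanked by the C4' ketone and the butanoyl carbonyl, then attacks the ester carbon C6' in a Dieckmann-type Claisen condensation, a 6-exo-trig closure that forms the C5'–C6' bond and carbocyclic ring B; loss of methoxide and enolisation of the three ring CH positions give the aromatic triol. The closest known reaction type is the Mg(OMe)2-mediated conversion of 6-(2-oxoalkyl)-4-hydroxy-2-pyrones and of 3,5,7-trioxo esters into acylphloroglucinols. No stereocentre is formed, since the two enolisable centres of 18 end as sp2 ring carbons. The step needs C-acylation to win over aldol closure, relactonisation and retro-Claisen cleavage: an aldol of C1' onto the butanoyl carbonyl would leave C1' quaternary, cannot aromatise and therefore reverts, whereas the Claisen product is removed irreversibly as a magnesium phenoxide. The free ring A phenol sits as a magnesium chelate with its own ketone, which keeps that carbonyl out of the reaction.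

Compound list
1 | 3-methylpentane-2,4-dione | CC(=O)C(C)C(C)=O | starting material
2 | dilithium 3-methylpenta-1,3-diene-2,4-diolate (enolate geometry not defined) | [Li+].[Li+].C=C([O-])C(C)=C(C)[O-] | intermediate
3 | 4-methyl-3,5-dioxohexanoic acid (C4 enolisable, racemic) | CC(=O)C(C)C(=O)CC(=O)O | intermediate
4 | 1-(1H-imidazol-1-yl)-4-methylhexane-1,3,5-trione (C4 enolisable, racemic) | CC(=O)C(C)C(=O)CC(=O)n1ccnc1 | intermediate
5 | 4-hydroxy-5,6-dimethyl-2H-pyran-2-one | CC1=C(C)C(O)=CC(=O)O1 | intermediate
6 | N-methoxy-N-methylbutanamide | CCCC(=O)N(C)OC | starting material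
7 | dilithium dianion of 5 (4-olate, 6-CH2 carbanion) | [Li+].[Li+].[CH2-]C1=C(C)C([O-])=CC(=O)O1 | intermediate
8 | dilithium salt of 4-hydroxy-6-[2-hydroxy-2-[methoxy(methyl)amino]pentyl]-5-methyl-2H-pyran-2-one (racemic tetrahedral adduct) | [Li+].[Li+].CCCC([O-])(CC1=C(C)C([O-])=CC(=O)O1)N(C)OC | intermediate
9 | 4-hydroxy-5-methyl-6-(2-oxopentyl)-2H-pyran-2-one | CCCC(=O)CC1=C(C)C(O)=CC(=O)O1 | intermediate
10 | 2,5-dimethylresorcinol (2,5-dimethylbenzene-1,3-diol) | Cc1cc(O)c(C)c(O)c1 | starting material
11 | butanoyl chloride | CCCC(=O)Cl | starting material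
12 | 1-(2,4-dihydroxy-3,6-dimethylphenyl)butan-1-one | CCCC(=O)c1c(C)cc(O)c(C)c1O | intermediate
13 | 1-(2-hydroxy-4-methoxy-3,6-dimethylphenyl)butan-1-one | CCCC(=O)c1c(C)cc(OC)c(C)c1O | intermediate
14 | 1-[5-[chloro(methoxy)methyl]-2-hydroxy-4-methoxy-3,6-dimethylphenyl]butan-1-one (racemic) | CCCC(=O)c1c(C)c(C(Cl)OC)c(OC)c(C)c1O | intermediate
15 | 3-butanoyl-4-hydroxy-6-methoxy-2,5-dimethylbenzaldehyde | CCCC(=O)c1c(C)c(C=O)c(OC)c(C)c1O | intermediate
16 | 3-[(3-butanoyl-4-hydroxy-6-methoxy-2,5-dimethylphenyl)methylidene]-5-methyl-6-(2-oxopentyl)-2H-pyran-2,4(3H)-dione (alkene geometry not defined) | CCCC(=O)CC1=C(C)C(=O)C(=Cc2c(C)c(C(=O)CCC)c(O)c(C)c2OC)C(=O)O1 | intermediate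
17 | 3-[(3-butanoyl-4-hydroxy-6-methoxy-2,5-dimethylphenyl)methyl]-4-hydroxy-5-methyl-6-(2-oxopentyl)-2H-pyran-2-one | CCCC(=O)CC1=C(C)C(O)=C(Cc2c(C)c(C(=O)CCC)c(O)c(C)c2OC)C(=O)O1 | intermediate
18 | methyl 2-[(3-butanoyl-4-hydroxy-6-methoxy-2,5-dimethylphenyl)methyl]-4-methyl-3,5,7-trioxodecanoate (C2 and C4 enolised, no defined configuration) | CCCC(=O)CC(=O)C(C)C(=O)C(Cc1c(C)c(C(=O)CCC)c(O)c(C)c1OC)C(=O)OC | intermediate
19 | 1-[3-[(3-butanoyl-2,4,6-trihydroxy-5-methylphenyl)methyl]-6-hydroxy-4-methoxy-2,5-dimethylphenyl]butan-1-one (no stereocentres) | CCCC(=O)c1c(C)c(Cc2c(O)c(C)c(O)c(C(=O)CCC)c2O)c(OC)c(C)c1O | target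

Total step count: 8. Longest linear sequence: 5 steps (steps 1, 2, 3, 7, 8; the ring A branch, steps 4, 5, 6, 7, 8, is equally long).

Steps most likely to fail

Step 8. Methoxide may fail to open the electron-rich, fully substituted pyrone anion. The opened chain may also relactonise, suffer retro-Claisen cleavage, or close through oxygen to a 4-pyranone during the acidic work-up. The fallback gives up de novo construction of ring B and sets out from aldehyde 15. Reductive amination with Me2NH and NaBH(OAc)3 should give the benzylic amine 1-[5-[(dimethylamino)methyl]-2-hydroxy-4-methoxy-3,6-dimethylphenyl]butan-1-one F1. In parallel, purchased 2-methylphloroglucinol (Cc1c(O)cc(O)cc1O) would be C-acylated with butanoyl chloride 11 (AlCl3, PhNO2) to 1-(2,4,6-trihydroxy-3-methylphenyl)butan-1-one F2, whose single free ring position is the future C1'. Heating F1 with F2 in dioxane should expel dimethylamine from the para-hydroxybenzylamine while the free position of F2 adds to the benzylic carbon (Mannich-base alkylation of a phloroglucinol). This comes back to the route at target 19.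

Step 7. Condensation of the doubly ortho-substituted, electron-rich aldehyde may be slow. Condensation at the side-chain methylene, or addition of a second pyrone to the arylidene, could then overtake hydride transfer. The fallback again sets out from 15. Chemoselective reduction of the formyl group with NaBH4 (MeOH, −20 °C; the hindered, chelated aryl ketone reacts far more slowly) should give the benzylic alcohol 1-[2-hydroxy-5-(hydroxymethyl)-4-methoxy-3,6-dimethylphenyl]butan-1-one F3. With pyrone 9 and catalytic TsOH in MeCN at 50 °C, the benzylic cation, stabilised by the para hydroxyl and the ortho methoxy group, should be captured at C3 of the pyrone; O-alkylation is reversible under these conditions. This dehydrative benzylation comes back to the route at precursor 17.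

Step 3. Proton transfer from the amide α-CH2 to the dianion, or incomplete formation of a poorly soluble dianion, may simply return 5. The fallback reverses the order of chain building and sets out from diketone 1. Its dienediolate 2 (2 equiv) would be acylated at the terminal carbon with methyl butanoate (CCCC(=O)OC) to give 3-methylnonane-2,4,6-trione F4. The trianion of F4 (LiN(iPr)2, 3.3 equiv, THF) should be carboxylated with CO2 at the terminal methyl group to give 4-methyl-3,5,7-trioxodecanoic acid F5. Lactonisation with CDI, as in step 2, comes back to the route at pyrone 9.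

Further compounds
F1 | step 8 | 1-[5-[(dimethylamino)methyl]-2-hydroxy-4-methoxy-3,6-dimethylphenyl]butan-1-one | CCCC(=O)c1c(C)c(CN(C)C)c(OC)c(C)c1O
F2 | step 8 | 1-(2,4,6-trihydroxy-3-methylphenyl)butan-1-one | CCCC(=O)c1c(O)cc(O)c(C)c1O
F3 | step 7 | 1-[2-hydroxy-5-(hydroxymethyl)-4-methoxy-3,6-dimethylphenyl]butan-1-one | CCCC(=O)c1c(C)c(CO)c(OC)c(C)c1O
F4 | step 3 | 3-methylnonane-2,4,6-trione | CCCC(=O)CC(=O)C(C)C(C)=O
F5 | step 3 | 4-methyl-3,5,7-trioxodecanoic acid | CCCC(=O)CC(=O)C(C)C(=O)CC(=O)O
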